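**Numbering used throughout:** 1 methyl 4-fluoro-3-methoxybenzoate; 2 its 5-pinacolboronate; 3 tert-butyl bromoacetate; 4 tert-butyl arylacetate; 5 arylacetic acid; 6 (S)-4-benzyl-2-oxazolidinone; 7 mixed pivalic anhydride; 8 N-arylacetyl oxazolidinone; 9 syringaldehyde; 10 O-benzylsyringaldehyde; 11 Z boron enolate; 12 boron aldolate; 13 syn aldol adduct; 14 1,3-diol; 15 primary trityl ether (precursor of the key step); 16 potassium alkoxide; 17 dihydrobenzofuran ester (product of the key step); 18 C5 benzylic alcohol; 19 methyl (triphenylphosphoranylidene)acetate; 20 C5 aldehyde; 21 acrylate; 22 detritylated acrylate; 23 target.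

## Analysis of the target

The target 23 is a neolignan built on a 2,3-dihydrobenzofuran. Benzo ring A carries a methoxy group on C7 and a methyl propanoate chain on C5; dihydrofuran ring B carries the 4-hydroxy-3,5-dimethoxyphenyl ring C on C2 and a hydroxymethyl group on C3. The two stereocentres are adjacent, C2 (S) and C3 (R), and the aryl and hydroxymethyl groups are trans on ring B. The sensitive points are:

- the free phenol para to C2, which with base can expel the O1 phenoxide through a quinone methide;
- the benzylic C2–O1 ether, which can ionise in acid or be hydrogenolysed;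
- the primary alcohol and the methyl ester.

The difficulty is the control of absolute and relative configuration at two neighbouring centres, one of them an aryl ether carbon. In addition, the oxygen on C2 and the oxygen of the C3 side chain must be kept apart, because either could close a five-membered ring onto ring A. The strategy rests on one positional fact: C5, which carries the propanoate, is para to C7a, the ring A carbon bonded to O1. A carbonyl group held at C5 as a methyl ester therefore makes C7a electrophilic enough for substitution by the C2 oxygen, and the same ester is afterwards the handle from which the three-carbon chain is grown.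

## Retrosynthetic reasoning

**End game, 23 back to 21.** No skeletal bond is cut. The phenol is unveiled last, so that it is never exposed to base or acid, by hydrogenolysis of the benzyl ether of 22 together with saturation of the side-chain double bond. The trityl group of 21 is removed one step earlier by mild acid methanolysis. Hydrogenolysis of a trityl ether is too slow to be counted on, and long exposure to the catalyst would endanger the C2–O1 bond.

**Side chain, 21 back to 17.** The Cα=Cβ bond of the acrylate is cut to give aldehyde 20 and the stabilised ylide 19. Aldehyde 20 comes from benzylic alcohol 18, and 18 from ester 17. The cut is made here because C5 must carry a carbonyl carbon for the key step anyway, and a two-carbon extension of that carbon is the shortest way to the propanoate.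

**Key disconnection, 17 back to 15.** The C7a–O1 bond is cut, which leads to the open-chain fluoroarene 15 with a free secondary hydroxyl on the future C2. The alternatives within ring B are less attractive. Cutting C2–O1 would need a displacement at an ionisable benzylic carbon, and cutting C2–C3 or C3–C3a would create stereocentres in the ring-forming step. Closing the ring at C7a creates no stereocentre, so the stereochemical problem is moved to an acyclic precursor. The forward reaction must make an aryl–oxygen bond from an alkoxide without touching the ester that activates it.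

**Protecting group and auxiliary, 15 back to 13.** The trityl ether of 15 is traced to diol 14, and 14 to the aldol adduct 13 by reductive removal of the auxiliary. The primary oxygen must be blocked because it is also separated from the fluorine-bearing carbon by a five-membered ring, and the block must not migrate to a neighbouring alkoxide.

**Aldol, 13 back to 8 and 10.** The C2–C3 bond is cut between the α-carbon of imide 8 and the carbonyl carbon of aldehyde 10. A syn aldol sets both stereocentres at once. When the C2 oxygen and ring A on C3 are later tied into ring B, the two remaining substituents (ring C on C2 and the carbonyl-derived carbon on C3) fall on opposite faces, so the syn adduct maps onto the trans ring. The (S) auxiliary 6 gives the (2S,3S) adduct, which becomes (2S,3R) in the ring numbering.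

**Ring A building block, 8 back to 1, and 10 back to 9.** Imide 8 comes from acid 5 and auxiliary 6. Acid 5 comes from its tert-butyl ester 4, chosen so that the acetic ester can be cleaved without touching the methyl benzoate. The aryl–CH2 bond of 4 is cut to boronate 2 and bromoacetate 3. Boronate 2 comes from the commercial arene 1 by C–H borylation at the only position whose largest neighbour is fluorine. Aldehyde 10 is the benzyl ether of 9.

## Alternatives that were turned down

**Alternative 1: ring A assembled on a preformed lactone.**
- Disconnection: ring A is cut at C3a–C4 and C7a–C7.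
- Forward key step: the cyclic silyl ketene acetal of the trans lactone A3 acts as an electron-rich two-carbon partner towards the bromopyrone A2. Cycloaddition, decarboxylative cycloreversion and loss of the silyloxy group should give the benzoate A1.
- For it: the aryl–oxygen bond is never made by substitution, since the lactone oxygen simply becomes O1. Ring B and both stereocentres are complete before the key step, and the C5 ester arrives with the new ring. On the security of the C–O bond it is stronger than the chosen route.
- Against it: A3 is a trans β,γ-disubstituted lactone that needs its own asymmetric synthesis, at least as long as the aldol sequence used here. A2 has to be prepared. The cycloaddition of a hindered, fully substituted ketene acetal needs heat. A1 carries bromine at C7, so a late carbon–oxygen coupling at a crowded position next to O1 is needed to install the methoxy group, and only then does the C5 end game begin.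
- Comparison: the chosen route buys ring A with fluorine, methoxy and ester already in place and spends no step on the C7 oxygen.

**Alternative 2: carbene insertion into the benzylic ether C–H bond.**
- Disconnection: the C2–C3 bond.
- Forward key step: the aryldiazoacetate A5 is decomposed by a chiral dirhodium tetracarboxylate, the carbene at C3 inserts into the C2–H bond of the benzylic ether, and an amidine base then equilibrates C3 to give the trans ester A4.
- For it: this is the shortest and most convergent plan. The stereochemistry comes from a catalyst, not from a stoichiometric auxiliary, and the propanoate chain is present from the start. On step count and atom economy it is stronger than the chosen route.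
- Against it: the enantioselectivity depends on the fit between catalyst and a substrate that is unusually crowded, with a methoxy group ortho to the ether oxygen and a bulky trichloroethyl ester. Oxonium ylide formation with benzyl shift can compete with insertion. The equilibration at C3 runs through an ester enolate that can expel the O1 phenoxide; re-addition would scramble C2 and so erode the enantiomeric purity. Finally the C3 ester must be reduced to the hydroxymethyl group in the presence of the methyl propanoate, which costs a selective cleavage and a separate reduction.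
- Comparison: the chosen route offers an auxiliary-controlled aldol of predictable sense with separable diastereomers, and a C3 that carries an oxygenated carbon and cannot be epimerised afterwards.

**Alternative 3: oxidative ring contraction of a flavanone.**
- Disconnection: the C3–C3a bond.
- Forward key step: the enol ether of the (2S)-flavanone A7, formed in an orthoformate with acid, is attacked at C3 by a hydroxy(tosyloxy)iodoarene (a trivalent iodine oxidant). The ring A carbon migrates from the carbonyl carbon to C3 and the trans ester A6 results.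
- For it: few steps from A7, C2 carried over, and C3 set trans by the anti migration.
- Against it: the group that must migrate is a ring A carbon deactivated by bromine, whereas the electron-rich ring C on C2 is the better migrating group, so the competing shift to an isoflavone skeleton is expected to dominate. The acidic medium can open the flavanone by retro-oxa-Michael reaction and racemise C2. An enantioenriched A7 is itself not trivial to obtain. From A6 an ester reduction, a Heck coupling with an acrylate ester at C5 and a hydrogenation are still needed, so nothing is saved.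
- Comparison: in the chosen route the electron-rich ring C is only the aldehyde partner of an aldol, and no migratory competition exists.

Key step: step 9

## Route

Assumption (remark on the chemistry): the α-aryl Z boron enolate 11 is taken to follow the same facial sense as α-alkyl Evans enolates, so that auxiliary 6 of (S) configuration leads to the (2S,3R) target.

Step 1
Reactants: 1 methyl 4-fluoro-3-methoxybenzoate
Product: 2 methyl 4-fluoro-3-methoxy-5-(4,4,5,5-tetramethyl-1,3,2-dioxaborolan-2-yl)benzoate
Conditions: [Ir(OMe)(cod)]2 (1.5 mol %), 4,4'-di-tert-butyl-2,2'-bipyridine (3 mol %), B2pin2 (0.6 equiv), THF, 60 °C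
Reagents that add atoms: bis(pinacolato)diboron, CC1(C)OB(OC1(C)C)B1OC(C)(C)C(C)(C)O1
Why: Iridium-catalysed aromatic C–H borylation is ruled by sterics; C2 lies between ester and methoxy, C6 is ortho to the ester, and only C5 has nothing larger than fluorine beside it, a position that fluorine also activates electronically.

Step 2
Reactants: 2 methyl 4-fluoro-3-methoxy-5-(4,4,5,5-tetramethyl-1,3,2-dioxaborolan-2-yl)benzoate; 3 tert-butyl bromoacetate
Product: 4 tert-butyl 2-[2-fluoro-3-methoxy-5-(methoxycarbonyl)phenyl]acetate
Conditions: Pd(OAc)2 (3 mol %), P(o-tolyl)3 (9 mol %), K3PO4, THF–H2O, rt to 50 °C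
Reagents that add atoms: none
Why: Suzuki–Miyaura coupling of an arylboron reagent with an α-bromoacetate, a known sp2–sp3 coupling in which the bulky triarylphosphine speeds reductive elimination from the palladium enolate; the tert-butyl ester keeps the new acetic ester distinguishable from the methyl benzoate.

Step 3
Reactants: 4 tert-butyl 2-[2-fluoro-3-methoxy-5-(methoxycarbonyl)phenyl]acetate
Product: 5 2-[2-fluoro-3-methoxy-5-(methoxycarbonyl)phenyl]acetic acid
Conditions: CF3CO2H, CH2Cl2, 0 °C to rt
Reagents that add atoms: none
Why: Acidolysis of the tert-butyl ester through the tert-butyl cation; the methyl ester, the aryl fluoride and the methyl ether are inert to these conditions.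

Step 4
Reactants: 5 2-[2-fluoro-3-methoxy-5-(methoxycarbonyl)phenyl]acetic acid; 6 (S)-4-benzyl-2-oxazolidinone
Product: 8 methyl 3-{2-[(4S)-4-benzyl-2-oxo-1,3-oxazolidin-3-yl]-2-oxoethyl}-4-fluoro-5-methoxybenzoate, via mixed pivalic anhydride 7 (not isolated)
Conditions: t-BuCOCl, Et3N, THF, −20 °C; then LiCl, 6, −20 °C to rt
Reagents that add atoms: none
Why: N-Acylation of the oxazolidinone through a mixed anhydride, attacked at the less hindered arylacetyl carbonyl; the lithium chloride and triethylamine variant avoids strong base, which an arylacetic acid derivative with an acidic α-position would not tolerate well.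

Step 5
Reactants: 9 syringaldehyde
Product: 10 4-(benzyloxy)-3,5-dimethoxybenzaldehyde
Conditions: BnBr, K2CO3, DMF, 60 °C
Reagents that add atoms: benzyl bromide, BrCc1ccccc1
Why: Williamson etherification of the acidic, para-formyl phenol; the benzyl ether stands up to boron enolate, borohydride, strong base and hydride chemistry and leaves at the end by hydrogenolysis.

Step 6
Reactants: 8 methyl 3-{2-[(4S)-4-benzyl-2-oxo-1,3-oxazolidin-3-yl]-2-oxoethyl}-4-fluoro-5-methoxybenzoate; 10 4-(benzyloxy)-3,5-dimethoxybenzaldehyde
Product: 13 methyl 3-[(2S,3S)-1-[(4S)-4-benzyl-2-oxo-1,3-oxazolidin-3-yl]-3-[4-(benzyloxy)-3,5-dimethoxyphenyl]-3-hydroxy-1-oxopropan-2-yl]-4-fluoro-5-methoxybenzoate, via Z dibutylboron enolate 11 (not isolated), via dibutylboron aldolate 12 (not isolated)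
Conditions: Bu2BOTf, i-Pr2NEt, CH2Cl2, −78 to 0 °C; then 10, −78 to 0 °C; then pH 7 buffer, MeOH, 30% H2O2, 0 °C
Reagents that add atoms: none
Why: Evans syn aldol reaction: the Z boron enolate 11 reacts through a closed chair transition state with the auxiliary carbonyl turned away from the enolate oxygen, and the aldehyde approaches the face opposite the benzyl group. This sets the α-carbon (future C3) and the carbinol carbon (future C2) together as the (2S,3S) syn adduct. The methyl benzoate has no α-hydrogen and is not enolised.

Step 7
Reactants: 13 methyl 3-[(2S,3S)-1-[(4S)-4-benzyl-2-oxo-1,3-oxazolidin-3-yl]-3-[4-(benzyloxy)-3,5-dimethoxyphenyl]-3-hydroxy-1-oxopropan-2-yl]-4-fluoro-5-methoxybenzoate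
Product: 14 methyl 3-[(1S,2R)-1-[4-(benzyloxy)-3,5-dimethoxyphenyl]-1,3-dihydroxypropan-2-yl]-4-fluoro-5-methoxybenzoate
Conditions: NaBH4, THF–H2O (4:1), 0 °C to rt
Reagents that add atoms: none
Why: Reductive removal of the auxiliary: borohydride in aqueous THF reduces the activated exocyclic imide carbonyl to the primary alcohol and releases 6 for recovery, while an aromatic methyl ester is not reduced under these conditions. No stereocentre is touched; the descriptor at the benzylic carbon changes from S to R only because the priorities change.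

Step 8
Reactants: 14 methyl 3-[(1S,2R)-1-[4-(benzyloxy)-3,5-dimethoxyphenyl]-1,3-dihydroxypropan-2-yl]-4-fluoro-5-methoxybenzoate
Product: 15 methyl 3-[(1S,2R)-1-[4-(benzyloxy)-3,5-dimethoxyphenyl]-1-hydroxy-3-(triphenylmethoxy)propan-2-yl]-4-fluoro-5-methoxybenzoate
Conditions: Ph3CCl, Et3N, DMAP (cat.), CH2Cl2, rt
Reagents that add atoms: trityl chloride, ClC(c1ccccc1)(c1ccccc1)c1ccccc1
Why: Tritylation is governed by the size of the electrophile and takes the primary hydroxyl in preference to the hindered secondary benzylic one; the resulting ether is stable to strong base and cannot migrate.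

Step 9
Reactants: 15 methyl 3-[(1S,2R)-1-[4-(benzyloxy)-3,5-dimethoxyphenyl]-1-hydroxy-3-(triphenylmethoxy)propan-2-yl]-4-fluoro-5-methoxybenzoate
Product: 17 methyl (2S,3R)-2-[4-(benzyloxy)-3,5-dimethoxyphenyl]-7-methoxy-3-[(triphenylmethoxy)methyl]-2,3-dihydro-1-benzofuran-5-carboxylate, via potassium alkoxide 16 (not isolated)
Conditions: KN(SiMe3)2 (1.1 equiv), THF (0.02 M), 0 °C to rt
Reagents that add atoms: none
Why: The hindered amide base removes the proton of the secondary benzylic alcohol, and alkoxide 16 adds to the fluorine-bearing carbon of ring A (the future C7a) to give a cyclohexadienyl anion whose charge sits on C7, C3a and C5 and is drawn from C5 into the ester carbonyl; loss of fluoride then restores the aromatic ring (addition–elimination, intramolecular nucleophilic aromatic substitution). The closest known reaction type is the closure of 2,3-dihydrobenzofurans and chromans by an alkoxide that displaces fluoride from a fluoroarene activated by a para ester or nitrile. Ring B closes in the 5-exo-trig mode: the oxygen attacks a trigonal carbon whose C7a=C7 bond lies outside the five-membered ring being formed. No stereocentre is created and no bond to C2 or C3 is touched, so the (2S,3R) configuration and the trans arrangement come unchanged from the syn aldol adduct. The step needs oxygen selectivity, which the trityl ether provides: the primary oxygen would close an equally good five-membered ring, and trityl, unlike a silyl group, cannot migrate to the neighbouring alkoxide. It needs site selectivity on ring A, which the substrate fixes: of the two carbons the tether can reach, only the one carrying fluorine has a leaving group, addition at the C–H carbon on the other side is reversible, and the methoxy-bearing carbon is meta to the tether and out of reach. It needs the ester to survive, which a non-nucleophilic base and high dilution should ensure, because ring closure is unimolecular and acyl transfer to another molecule is not.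

Step 10
Reactants: 17 methyl (2S,3R)-2-[4-(benzyloxy)-3,5-dimethoxyphenyl]-7-methoxy-3-[(triphenylmethoxy)methyl]-2,3-dihydro-1-benzofuran-5-carboxylate
Product: 18 {(2S,3R)-2-[4-(benzyloxy)-3,5-dimethoxyphenyl]-7-methoxy-3-[(triphenylmethoxy)methyl]-2,3-dihydro-1-benzofuran-5-yl}methanol
Conditions: i-Bu2AlH (2.5 equiv), CH2Cl2, −78 to 0 °C; aq. KNaC4H4O6 (potassium sodium tartrate) work-up
Reagents that add atoms: none
Why: Hydride reduction of the aromatic methyl ester to the benzylic alcohol; trityl, benzyl and methyl ethers and the ring B ether are inert to the aluminium hydride.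

Step 11
Reactants: 18 {(2S,3R)-2-[4-(benzyloxy)-3,5-dimethoxyphenyl]-7-methoxy-3-[(triphenylmethoxy)methyl]-2,3-dihydro-1-benzofuran-5-yl}methanol; 19 methyl (triphenylphosphoranylidene)acetate
Product: 21 methyl (2E)-3-{(2S,3R)-2-[4-(benzyloxy)-3,5-dimethoxyphenyl]-7-methoxy-3-[(triphenylmethoxy)methyl]-2,3-dihydro-1-benzofuran-5-yl}prop-2-enoate, via C5 aldehyde 20 (not isolated)
Conditions: MnO2 (10 equiv), 19 (1.3 equiv), CH2Cl2, rt to 40 °C
Reagents that add atoms: none
Why: Tandem oxidation–Wittig olefination: MnO2 oxidises the electron-rich benzylic alcohol to aldehyde 20, which the stabilised ylide traps in the same flask as the E acrylate; the alkene geometry is of no consequence because the double bond is hydrogenated later.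

Step 12
Reactants: 21 methyl (2E)-3-{(2S,3R)-2-[4-(benzyloxy)-3,5-dimethoxyphenyl]-7-methoxy-3-[(triphenylmethoxy)methyl]-2,3-dihydro-1-benzofuran-5-yl}prop-2-enoate
Product: 22 methyl (2E)-3-{(2S,3R)-2-[4-(benzyloxy)-3,5-dimethoxyphenyl]-3-(hydroxymethyl)-7-methoxy-2,3-dihydro-1-benzofuran-5-yl}prop-2-enoate
Conditions: p-TsOH·H2O (10 mol %), MeOH–CH2Cl2 (1:1), 0 °C to rt
Reagents that add atoms: none
Why: Acid-catalysed methanolysis of the trityl ether through the trityl cation, which is far more stable than the cation that ionisation of C2–O1 would give while the phenol is still benzylated; methanol as solvent leaves the methyl ester unchanged.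

Step 13
Reactants: 22 methyl (2E)-3-{(2S,3R)-2-[4-(benzyloxy)-3,5-dimethoxyphenyl]-3-(hydroxymethyl)-7-methoxy-2,3-dihydro-1-benzofuran-5-yl}prop-2-enoate
Product: 23 methyl 3-[(2S,3R)-2-(4-hydroxy-3,5-dimethoxyphenyl)-3-(hydroxymethyl)-7-methoxy-2,3-dihydro-1-benzofuran-5-yl]propanoate
Conditions: H2 (1 atm), Pd/C (10 wt %), EtOAc–MeOH, rt
Reagents that add atoms: none
Why: Catalytic hydrogenation saturates the conjugated double bond and hydrogenolyses the primary O-benzyl ether of the phenol; the secondary, ring-bound benzylic C2–O1 ether is cleaved much more slowly, as in debenzylations of flavans and related cyclic benzylic ethers, so the reaction is stopped once the benzyl group has gone.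

## Compound list

1 | methyl 4-fluoro-3-methoxybenzoate | COC(=O)c1ccc(F)c(OC)c1 | starting material
2 | methyl 4-fluoro-3-methoxy-5-(4,4,5,5-tetramethyl-1,3,2-dioxaborolan-2-yl)benzoate | COC(=O)c1cc(OC)c(F)c(c1)B1OC(C)(C)C(C)(C)O1 | intermediate
3 | tert-butyl bromoacetate | CC(C)(C)OC(=O)CBr | starting material
4 | tert-butyl 2-[2-fluoro-3-methoxy-5-(methoxycarbonyl)phenyl]acetate | COC(=O)c1cc(OC)c(F)c(c1)CC(=O)OC(C)(C)C | intermediate
5 | 2-[2-fluoro-3-methoxy-5-(methoxycarbonyl)phenyl]acetic acid | COC(=O)c1cc(OC)c(F)c(c1)CC(=O)O | intermediate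
6 | (S)-4-benzyl-2-oxazolidinone | O=C1OC[C@H](Cc2ccccc2)N1 | starting material
7 | 2-[2-fluoro-3-methoxy-5-(methoxycarbonyl)phenyl]acetic pivalic anhydride | COC(=O)c1cc(OC)c(F)c(c1)CC(=O)OC(=O)C(C)(C)C | intermediate (not isolated)
8 | methyl 3-{2-[(4S)-4-benzyl-2-oxo-1,3-oxazolidin-3-yl]-2-oxoethyl}-4-fluoro-5-methoxybenzoate | COC(=O)c1cc(OC)c(F)c(c1)CC(=O)N1C(=O)OC[C@@H]1Cc1ccccc1 | intermediate
9 | syringaldehyde (4-hydroxy-3,5-dimethoxybenzaldehyde) | COc1cc(C=O)cc(OC)c1O | starting material
10 | 4-(benzyloxy)-3,5-dimethoxybenzaldehyde | COc1cc(C=O)cc(OC)c1OCc1ccccc1 | intermediate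
11 | Z dibutylboron enolate of 8 | CCCCB(CCCC)O/C(=C\c1cc(C(=O)OC)cc(OC)c1F)N1C(=O)OC[C@@H]1Cc1ccccc1 | intermediate (not isolated)
12 | dibutylboron aldolate of 13 | O=C(N1C(=O)OC[C@@H]1Cc1ccccc1)[C@@H](c1cc(C(=O)OC)cc(OC)c1F)[C@H](OB(CCCC)CCCC)c1cc(OC)c(OCc2ccccc2)c(OC)c1 | intermediate (not isolated)
13 | methyl 3-[(2S,3S)-1-[(4S)-4-benzyl-2-oxo-1,3-oxazolidin-3-yl]-3-[4-(benzyloxy)-3,5-dimethoxyphenyl]-3-hydroxy-1-oxopropan-2-yl]-4-fluoro-5-methoxybenzoate | O=C(N1C(=O)OC[C@@H]1Cc1ccccc1)[C@@H](c1cc(C(=O)OC)cc(OC)c1F)[C@H](O)c1cc(OC)c(OCc2ccccc2)c(OC)c1 | intermediate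
14 | methyl 3-[(1S,2R)-1-[4-(benzyloxy)-3,5-dimethoxyphenyl]-1,3-dihydroxypropan-2-yl]-4-fluoro-5-methoxybenzoate | COC(=O)c1cc(OC)c(F)c(c1)[C@H](CO)[C@@H](c1cc(OC)c(OCc2ccccc2)c(OC)c1)O | intermediate
15 | methyl 3-[(1S,2R)-1-[4-(benzyloxy)-3,5-dimethoxyphenyl]-1-hydroxy-3-(triphenylmethoxy)propan-2-yl]-4-fluoro-5-methoxybenzoate | COC(=O)c1cc(OC)c(F)c(c1)[C@H](COC(c1ccccc1)(c1ccccc1)c1ccccc1)[C@@H](c1cc(OC)c(OCc2ccccc2)c(OC)c1)O | intermediate
16 | potassium (1S,2R)-1-[4-(benzyloxy)-3,5-dimethoxyphenyl]-2-[2-fluoro-3-methoxy-5-(methoxycarbonyl)phenyl]-3-(triphenylmethoxy)propan-1-olate | COC(=O)c1cc(OC)c(F)c(c1)[C@H](COC(c1ccccc1)(c1ccccc1)c1ccccc1)[C@@H](c1cc(OC)c(OCc2ccccc2)c(OC)c1)[O-].[K+] | intermediate (not isolated)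
17 | methyl (2S,3R)-2-[4-(benzyloxy)-3,5-dimethoxyphenyl]-7-methoxy-3-[(triphenylmethoxy)methyl]-2,3-dihydro-1-benzofuran-5-carboxylate | COC(=O)c1cc(OC)c2c(c1)[C@H](COC(c1ccccc1)(c1ccccc1)c1ccccc1)[C@@H](c1cc(OC)c(OCc3ccccc3)c(OC)c1)O2 | intermediate
18 | {(2S,3R)-2-[4-(benzyloxy)-3,5-dimethoxyphenyl]-7-methoxy-3-[(triphenylmethoxy)methyl]-2,3-dihydro-1-benzofuran-5-yl}methanol | OCc1cc(OC)c2c(c1)[C@H](COC(c1ccccc1)(c1ccccc1)c1ccccc1)[C@@H](c1cc(OC)c(OCc3ccccc3)c(OC)c1)O2 | intermediate
19 | methyl (triphenylphosphoranylidene)acetate | COC(=O)C=P(c1ccccc1)(c1ccccc1)c1ccccc1 | starting material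
20 | (2S,3R)-2-[4-(benzyloxy)-3,5-dimethoxyphenyl]-7-methoxy-3-[(triphenylmethoxy)methyl]-2,3-dihydro-1-benzofuran-5-carbaldehyde | O=Cc1cc(OC)c2c(c1)[C@H](COC(c1ccccc1)(c1ccccc1)c1ccccc1)[C@@H](c1cc(OC)c(OCc3ccccc3)c(OC)c1)O2 | intermediate (not isolated)
21 | methyl (2E)-3-{(2S,3R)-2-[4-(benzyloxy)-3,5-dimethoxyphenyl]-7-methoxy-3-[(triphenylmethoxy)methyl]-2,3-dihydro-1-benzofuran-5-yl}prop-2-enoate | COC(=O)/C=C/c1cc(OC)c2c(c1)[C@H](COC(c1ccccc1)(c1ccccc1)c1ccccc1)[C@@H](c1cc(OC)c(OCc3ccccc3)c(OC)c1)O2 | intermediate
22 | methyl (2E)-3-{(2S,3R)-2-[4-(benzyloxy)-3,5-dimethoxyphenyl]-3-(hydroxymethyl)-7-methoxy-2,3-dihydro-1-benzofuran-5-yl}prop-2-enoate | COC(=O)/C=C/c1cc(OC)c2c(c1)[C@H](CO)[C@@H](c1cc(OC)c(OCc3ccccc3)c(OC)c1)O2 | intermediate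
23 | methyl 3-[(2S,3R)-2-(4-hydroxy-3,5-dimethoxyphenyl)-3-(hydroxymethyl)-7-methoxy-2,3-dihydro-1-benzofuran-5-yl]propanoate | COC(=O)CCc1cc(OC)c2c(c1)[C@H](CO)[C@@H](c1cc(OC)c(O)c(OC)c1)O2 | target

## Step count and risk

Total steps: 13. Longest linear sequence: 12 (steps 1 to 4 and 6 to 13; step 5 is a one-step branch).

**Step 9 (key step).** The most likely failure is a ring closure too slow to win. Ring A is activated by a single para ester, and the methoxy group beside fluorine and the alkyl substituent both work against it. On warming, acyl transfer from the ester of one molecule to the alkoxide of another, or simple decay of the base, could then take over. The fallback raises the activation by changing the C5 group before closure. It sets out from 15. Reduction with i-Bu2AlH should give the benzylic alcohol (1S,2R)-1-[4-(benzyloxy)-3,5-dimethoxyphenyl]-2-[2-fluoro-5-(hydroxymethyl)-3-methoxyphenyl]-3-(triphenylmethoxy)propan-1-ol F1. Oxidation with catalytic TEMPO and PhI(OAc)2 is selective for the primary over the hindered secondary benzylic alcohol (MnO2 would attack both) and should give the fluoro aldehyde 3-[(1S,2R)-1-[4-(benzyloxy)-3,5-dimethoxyphenyl]-1-hydroxy-3-(triphenylmethoxy)propan-2-yl]-4-fluoro-5-methoxybenzaldehyde F2. A formyl group is a stronger para acceptor than an ester, so Cs2CO3 in DMF at 60 °C should close ring B by the same fluoride displacement. The fallback comes back to the route at 20, which is then olefinated with 19 as in step 11 without the oxidant.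

**Step 6.** The α-aryl enolate is stabilised and the aldehyde is electron-rich, so the addition may be slow and reversible. Retro-aldol cleavage and epimerisation of the acidic α-centre in the adduct would erode both conversion and diastereoselectivity. The fallback changes auxiliary and metal and sets out from 5. Coupling with (S)-4-benzyl-1,3-thiazolidine-2-thione (S=C1SC[C@H](Cc2ccccc2)N1) using EDC and DMAP should give the thioimide methyl 3-{2-[(4S)-4-benzyl-2-thioxo-1,3-thiazolidin-3-yl]-2-oxoethyl}-4-fluoro-5-methoxybenzoate F3. Its chlorotitanium enolate (TiCl4, i-Pr2NEt, N-methyl-2-pyrrolidinone, CH2Cl2, 0 °C) should add to 10 in the same syn sense to give methyl 3-[(2S,3S)-1-[(4S)-4-benzyl-2-thioxo-1,3-thiazolidin-3-yl]-3-[4-(benzyloxy)-3,5-dimethoxyphenyl]-3-hydroxy-1-oxopropan-2-yl]-4-fluoro-5-methoxybenzoate F4. The thioimide is cleaved by NaBH4 at 0 °C much faster than an oxazolidinone imide, and the fallback comes back to the route at 14.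

**Step 7.** Hydride attack at the hindered exocyclic carbonyl may be slow enough for the basic medium to cause retro-aldol cleavage, epimerisation at the α-carbon or opening of the oxazolidinone ring instead. The fallback separates cleavage from reduction and sets out from 13. LiOH and H2O2 in THF–H2O at 0 °C, where the hydroperoxide anion is a weak base and attacks only the exocyclic carbonyl, should give (2S,3S)-3-[4-(benzyloxy)-3,5-dimethoxyphenyl]-2-[2-fluoro-3-methoxy-5-(methoxycarbonyl)phenyl]-3-hydroxypropanoic acid F5. BH3·SMe2 in THF reduces a carboxylic acid in the presence of a methyl ester, and the fallback comes back to the route at 14.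

**Step 2.** Protodeboronation of the ortho-fluoro arylboronate in aqueous base, or slow transmetalation in the sp2–sp3 coupling, could leave mainly 1. The fallback inverts the polarity of the coupling and sets out from 2. CuBr2 in MeOH–H2O at 80 °C should give the aryl bromide methyl 3-bromo-4-fluoro-5-methoxybenzoate F6. This is coupled, with Pd(dba)2 and a bulky electron-rich phosphine in THF, with the Reformatsky reagent bromo(2-tert-butoxy-2-oxoethyl)zinc F7, made from 3 and zinc; a zinc enolate tolerates the methyl ester. The fallback comes back to the route at 4.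

**Step 13.** Once the phenol is free, continued exposure to hydrogen on palladium could hydrogenolyse the benzylic C2–O1 bond and open ring B. The fallback takes the two reductions apart and sets out from 22. Magnesium in methanol reduces the cinnamate double bond by electron transfer, without a hydrogenolysis catalyst, and should give the saturated benzyl ether methyl 3-{(2S,3R)-2-[4-(benzyloxy)-3,5-dimethoxyphenyl]-3-(hydroxymethyl)-7-methoxy-2,3-dihydro-1-benzofuran-5-yl}propanoate F8. The benzyl group is then removed by transfer hydrogenolysis (Pd/C, a limited excess of 1,4-cyclohexadiene, EtOH, rt), in which the hydrogen donor is the limiting reagent and the reaction should stop after the weakest benzylic C–O bond has been cleaved. The fallback comes back to the route at 23.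

## Further compounds

F1 | step 9 | (1S,2R)-1-[4-(benzyloxy)-3,5-dimethoxyphenyl]-2-[2-fluoro-5-(hydroxymethyl)-3-methoxyphenyl]-3-(triphenylmethoxy)propan-1-ol | OCc1cc(OC)c(F)c(c1)[C@H](COC(c1ccccc1)(c1ccccc1)c1ccccc1)[C@@H](c1cc(OC)c(OCc2ccccc2)c(OC)c1)O
F2 | step 9 | 3-[(1S,2R)-1-[4-(benzyloxy)-3,5-dimethoxyphenyl]-1-hydroxy-3-(triphenylmethoxy)propan-2-yl]-4-fluoro-5-methoxybenzaldehyde | O=Cc1cc(OC)c(F)c(c1)[C@H](COC(c1ccccc1)(c1ccccc1)c1ccccc1)[C@@H](c1cc(OC)c(OCc2ccccc2)c(OC)c1)O
F3 | step 6 | methyl 3-{2-[(4S)-4-benzyl-2-thioxo-1,3-thiazolidin-3-yl]-2-oxoethyl}-4-fluoro-5-methoxybenzoate | COC(=O)c1cc(OC)c(F)c(c1)CC(=O)N1C(=S)SC[C@@H]1Cc1ccccc1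
F4 | step 6 | methyl 3-[(2S,3S)-1-[(4S)-4-benzyl-2-thioxo-1,3-thiazolidin-3-yl]-3-[4-(benzyloxy)-3,5-dimethoxyphenyl]-3-hydroxy-1-oxopropan-2-yl]-4-fluoro-5-methoxybenzoate | O=C(N1C(=S)SC[C@@H]1Cc1ccccc1)[C@@H](c1cc(C(=O)OC)cc(OC)c1F)[C@H](O)c1cc(OC)c(OCc2ccccc2)c(OC)c1
F5 | step 7 | (2S,3S)-3-[4-(benzyloxy)-3,5-dimethoxyphenyl]-2-[2-fluoro-3-methoxy-5-(methoxycarbonyl)phenyl]-3-hydroxypropanoic acid | OC(=O)[C@@H](c1cc(C(=O)OC)cc(OC)c1F)[C@H](O)c1cc(OC)c(OCc2ccccc2)c(OC)c1
F6 | step 2 | methyl 3-bromo-4-fluoro-5-methoxybenzoate | COC(=O)c1cc(OC)c(F)c(Br)c1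
F7 | step 2 | bromo(2-tert-butoxy-2-oxoethyl)zinc | CC(C)(C)OC(=O)C[Zn]Br
F8 | step 13 | methyl 3-{(2S,3R)-2-[4-(benzyloxy)-3,5-dimethoxyphenyl]-3-(hydroxymethyl)-7-methoxy-2,3-dihydro-1-benzofuran-5-yl}propanoate | COC(=O)CCc1cc(OC)c2c(c1)[C@H](CO)[C@@H](c1cc(OC)c(OCc3ccccc3)c(OC)c1)O2
A1 | alternative 1 | methyl (2S,3R)-2-[4-(benzyloxy)-3,5-dimethoxyphenyl]-7-bromo-3-{[(tert-butyldimethylsilyl)oxy]methyl}-2,3-dihydro-1-benzofuran-5-carboxylate | COC(=O)c1cc(Br)c2c(c1)[C@H](CO[Si](C)(C)C(C)(C)C)[C@@H](c1cc(OC)c(OCc3ccccc3)c(OC)c1)O2
A2 | alternative 1 | methyl 3-bromo-2-oxo-2H-pyran-5-carboxylate (methyl 3-bromocoumalate) | COC(=O)C1=COC(=O)C(Br)=C1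
A3 | alternative 1 | (4R,5S)-5-[4-(benzyloxy)-3,5-dimethoxyphenyl]-4-{[(tert-butyldimethylsilyl)oxy]methyl}oxolan-2-one | O=C1C[C@H](CO[Si](C)(C)C(C)(C)C)[C@@H](c2cc(OC)c(OCc3ccccc3)c(OC)c2)O1
A4 | alternative 2 | 2,2,2-trichloroethyl (2S,3S)-2-[4-(benzyloxy)-3,5-dimethoxyphenyl]-7-methoxy-5-(3-methoxy-3-oxopropyl)-2,3-dihydro-1-benzofuran-3-carboxylate | COC(=O)CCc1cc(OC)c2c(c1)[C@H](C(=O)OCC(Cl)(Cl)Cl)[C@@H](c1cc(OC)c(OCc3ccccc3)c(OC)c1)O2
A5 | alternative 2 | 2,2,2-trichloroethyl 2-{2-[(4-benzyloxy-3,5-dimethoxyphenyl)methoxy]-3-methoxy-5-(3-methoxy-3-oxopropyl)phenyl}-2-diazoacetate | COC(=O)CCc1cc(OC)c(OCc2cc(OC)c(OCc3ccccc3)c(OC)c2)c(c1)C(=[N+]=[N-])C(=O)OCC(Cl)(Cl)Cl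
A6 | alternative 3 | methyl (2S,3S)-2-[4-(benzyloxy)-3,5-dimethoxyphenyl]-5-bromo-7-methoxy-2,3-dihydro-1-benzofuran-3-carboxylate | Brc1cc(OC)c2c(c1)[C@H](C(=O)OC)[C@@H](c1cc(OC)c(OCc3ccccc3)c(OC)c1)O2
A7 | alternative 3 | (2S)-2-[4-(benzyloxy)-3,5-dimethoxyphenyl]-6-bromo-8-methoxy-2,3-dihydro-4H-chromen-4-one | O=C1C[C@@H](c2cc(OC)c(OCc3ccccc3)c(OC)c2)Oc2c(OC)cc(Br)cc12
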